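Locants used throughout: the unprimed dihydrobenzofuran is O1, C2, C3, C3a–C7a (benzo ring A, ring B = aryl on C2, ring F = styryl arene on C5); the primed one is O1', C2', C3', C3a'–C7a' (benzo ring C, ring D = aryl on C3', ring E = aryl on C2').

## The problem

trans-Diptoindonesin B (33) is a resveratrol trimer built from two trans-2,3-diaryl-2,3-dihydrobenzofurans: the unprimed unit carries ring B (4-hydroxyphenyl) on C2 and an (E)-3,5-dihydroxystyryl arm on C5 of ring A, and its C3 is bonded to C4' of the primed unit, which carries ring D (3,5-dihydroxyphenyl) on C3' and ring E (4-hydroxyphenyl) on C2'. Read from the SMILES, the four stereocentres are 2S, 3S, 2'S and 3'S, that is, two trans pairs. The pairs lie on either side of the C3–C4' bond and cannot be relied on to control each other, so each needs its own source of absolute configuration. Within a pair the diarylmethine carbon (C3, C3') is configurationally robust, whereas the oxygen-bearing carbon (C2, C2') is a 4-oxybenzylic ether that can ionise and re-close; trans is therefore the thermodynamic outcome and C3/C3' can correct C2/C2', but not the reverse. Ring C is the crowded centre of the molecule: a 1,2,3,5-tetrasubstituted resorcinol with oxygen on C7a' and C6' and two diarylmethine carbons on the neighbouring positions C3a' and C4', a pattern that substitution of a ready-made resorcinol does not deliver cleanly. The benzylic C2–O1 and C2'–O1' bonds (acid, Lewis acid, hydrogenolysis), the electron-rich stilbene (acid, oxidants, hydrogenation, light) and seven phenols (oxidation) argue for robust ethers until the last step and for a late introduction of the stilbene. The enabling feature is that C3a'–C7a'–O1' together with C3' and C2' is a γ-butyrolactone in disguise (α-carbon, carbonyl carbon, ring oxygen, β- and γ-carbon), while the remaining carbons C4'–C5'–C6'–C7', with oxygen on C6' and a carbon substituent on C4', are C6–C5–C4–C3 of a 4-methoxy-6-alkyl-2-pyrone; ring C can thus be grown by a [4+2] union of a lactone ketene acetal with such a pyrone, with CO2 and a silanol as the only by-products.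

## Retrosynthesis

**33 from 32.** The seven O–CH3 bonds are cut last. Methyl ethers are chosen because the C6' oxygen arrives as the pyrone methoxy group, the other aryl rings come from inexpensive methoxyarenes, and methyl ethers survive amide bases, heat, Grignard reagents, fluoride and palladium. Benzyl ethers would not survive the hydrogenolysis planned for ring C and silyl ethers would not survive the desilylation. The forward step must cleave seven ethers without opening the two benzylic C–O bonds.

**32 from 30 and 31.** The C5–vinyl bond is cut (Mizoroki–Heck). Against an olefination of a C5 aldehyde, the aryl bromide of 30 needs no redox adjustment, is inert to the steps that precede it, and the coupling with styrene 31 gives the E-alkene directly. The stilbene thereby appears only one step before the end.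

**30 from 24 and 27.** Ring A's dihydrofuran is cut at C2–C3 and C2–O1, a [4+1] disconnection to the ortho-quinone methide released from sulfone 24 and the 4-methoxybenzylidene unit of chiral sulfonium salt 27 (from sulfide 25 and bromide 26). Against an acid cyclodehydration, which would need C3 set beforehand, this cut creates C2 and C3 together under reagent control, and 24 carries no stereochemical information at ring A. The forward reaction must be trans-selective, and the ylide must dominate the bias of the chiral ring C substituent.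

**24 from 20 and 21.** The C3–C3a bond is cut: sulfone 24 comes from diol 23, the adduct of aldehyde 20 and the aryl Grignard reagent from 4-bromo-2-iodophenol 21. The iodide is preferred to a dibromide because iodine–magnesium exchange is unambiguous and leaves the bromide for the Heck step. No phenol protection is needed if the phenoxide is formed first.

**20 from 17.** These are functional-group changes at one carbon and one halogen: aldehyde 20 from alcohol 19, from silyl ether 18, from bromide 17. The future C3 rides through the ring-forming step as a silyloxymethyl group, because an aldehyde would be attacked by the ketene acetal and an ester would blur the regiochemistry. The C7' bromine of 17 is an auxiliary that is removed by hydrogenolysis.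

**17 from 9 and 14 (key cut).** Ring C is cut at C3a'–C4' and C7a'–C7'. The neighbouring cut (C3'–C3a' and O1'–C7a', ring C bought as an arene) would bring back the 1,2,3,5-substitution problem. The chosen cut places every substituent by the way the two partners are made: the lactone-derived ketene silyl acetal 9 brings C3a', C7a', O1' and both stereocentres, and pyrone 14 brings C4'–C7' with the methoxy group and the C3 handle. A 4-alkoxy-2-pyrone is a reluctant electrophilic diene, so 14 carries a bromine on C3, which lowers the pyrone LUMO, reinforces the regiochemistry and ends up on C7'. The forward reaction must be regioselective, lose CO2, and aromatise by loss of silanol while keeping O1' in the ring.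

**14 from 10.** The pyrone is derived from commercial 10 without any C–C bond formation: oxidation of the C6 methyl group to aldehyde 11, reduction to alcohol 12, silylation to 13 and bromination at C3 to 14.

**9 from 8, 6, 4, 1, 2 and 5.** Acetal 9 is the O-silylated enolate of trans-lactone 8. Lactone 8 is cut at O1–C5 back to hydroxy ester 7 and keto ester 6; 6 is cut at the Cα–CH2 bond to deoxybenzoin 4 and bromoacetate 5; 4 is cut at the aryl–carbonyl bond to acid 1 and anisole 2. The enolisable α-aryl ketone of 6 allows one catalytic reduction with dynamic kinetic resolution to fix C3' (lactone C4). C2' (lactone C5) is then set thermodynamically by ionising lactonisation, so only the robust centre needs kinetic control.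

## Roads not taken

**Alternative 1:** Both dihydrofurans are cut across C2–C3/C2–O1 and C2'–C3'/C2'–O1', leading to bis-sulfone A1 and two equivalents of salt 27. In the forward step base releases two ortho-quinone methides and each takes up one ylide carbon, giving A2, which is the same compound as 30.
- Merits: every step is of a known type, one reagent sets all four stereocentres in one flask, and the route to A2 is shorter than the chosen route to 30 by several steps.
- Weak points: A1 carries two diarylmethyl sulfones on the adjacent carbons C3a' and C4'; the second quinone methide must form and react next to the first new ring; two independent reagent-controlled events multiply any error into diastereomers of a late compound; and ring C must be bought as a resorcinol and its substitution pattern introduced by directed substitution.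
- Comparison: on step count and precedent this road is better. The chosen plan sets against it that C2'/C3' are fixed catalytically on a small lactone whose enantiopurity can be upgraded and checked, that only one ylide event takes place on advanced material, and that the substitution pattern of ring C is fixed by construction. The [4+1] logic of this alternative is kept as the fallback for ring C.

**Alternative 2:** Ring C is bought as an aryne and the C3–C4' and C3a'–C3' bonds are cut, leading to keto lactone A3 and silyl triflate A4. In the forward step fluoride releases the aryne from A4, the enolate carbon of A3 adds to the aryne carbon remote from the methoxy group, the aryl anion closes onto the ketone, and the four-membered alkoxide opens again to give A5.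
- Merits: one step joins rings A, C and D, and the methoxy group next to the aryne dictates the regiochemistry.
- Weak points: A5 holds none of the four stereocentres and its C3 is an enolisable lactone carbon. C2 with ring B, C2' with ring E and the O1'–C2' bond still have to be added; a lactone carbonyl and a diaryl ketone must each be turned into a stereodefined sp3 carbon; and the C7a' methyl ether must be cleaved selectively.
- Comparison: this road is more convergent at the skeleton stage, but it postpones the whole stereochemical problem to compounds with labile centres. The chosen plan has solved half of it before ring C exists.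

**Alternative 3:** Ring A is cut at O1–C7a, and the C2–aryl and C3–C3a bonds are made together from alkenyl boronate A6, triflate A7 and aryllithium A8. In the forward step A8 adds to boron, and the arylpalladium species from A7, with a chiral Mandyphos ligand, triggers migration of the 4-methoxyphenyl group to C2 as the ring A aryl is delivered to C3, giving boronic ester A9. Oxidation of the C–B bond and displacement of fluoride by the C2 alkoxide would then close O1–C7a.
- Merits: both ring A centres come from a chiral catalyst, their relative configuration follows from the anti addition across the E-alkene, and no stoichiometric chiral reagent is used.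
- Weak points: A6 still requires all of ring C (it would be made from aldehyde 20), so only the endgame changes; β-aryl alkenyl boronates are among the slower substrates; the catalyst must override a chiral substrate; and oxidation, ring closure and conversion of the ester into the styryl arm cost several more steps than one annulation and one Heck coupling.
- Comparison: this road is better in that the chirality of ring A is catalytic. The chosen plan reaches 30 from 20 in three steps with the bromide ready for coupling, and its chiral sulfide is cheap and recoverable.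

Key step: step 9

Assumptions (one line each):
- In step 3 the (R,R)-catalyst is taken to give the (R)-carbinol, as usual for aryl ketones, and the reduction to take the Felkin-type (syn) course, so that the (3R)-ketone is the one consumed; if the pairing proves opposite, the (S,S)-catalyst is used and nothing else changes.
- In step 16 the (1R,4R,5R)-sulfide is taken to transfer the 4-methoxybenzylidene unit with the (2S) sense; if it proves opposite, the enantiomeric sulfide from (S)-limonene is used in the same way.

## Steps

Step 1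
Reactants: 1 3,5-dimethoxyphenylacetic acid; 2 anisole
Product: 4 2-(3,5-dimethoxyphenyl)-1-(4-methoxyphenyl)ethan-1-one, via 3,5-dimethoxyphenylacetyl chloride 3 (not isolated)
Conditions: (COCl)2, DMF (cat.), CH2Cl2, 0 °C to rt; then anisole (5 equiv), AlCl3, CH2Cl2, 0 °C
Reagents that add atoms: none
Why: Friedel–Crafts acylation of anisole is para-selective, and the excess of anisole should outcompete self-acylation of the dimethoxyphenyl ring.

Step 2
Reactants: 4 2-(3,5-dimethoxyphenyl)-1-(4-methoxyphenyl)ethan-1-one; 5 ethyl bromoacetate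
Product: 6 ethyl 3-(3,5-dimethoxyphenyl)-4-(4-methoxyphenyl)-4-oxobutanoate (racemic)
Conditions: NaN(SiMe3)2, THF, −78 °C; then 5, −78 to 0 °C
Reagents that add atoms: none
Why: Enolate alkylation (SN2) of a deoxybenzoin with a reactive α-halo ester; the new stereocentre is formed racemic and is meant to stay enolisable for the next step.

Step 3
Reactants: 6 ethyl 3-(3,5-dimethoxyphenyl)-4-(4-methoxyphenyl)-4-oxobutanoate (racemic)
Product: 8 (4R,5S)-4-(3,5-dimethoxyphenyl)-5-(4-methoxyphenyl)oxolan-2-one, via syn hydroxy ester 7 (not isolated)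
Conditions: RuCl(p-cymene)[(R,R)-TsDPEN] (2 mol%), HCO2H, Et3N, DMF, 40 °C; then CF3CO2H, CH2Cl2, 0 °C to rt
Reagents that add atoms: none
Why: Asymmetric transfer hydrogenation (Noyori–Ikariya type) with dynamic kinetic resolution: the α-aryl ketone racemises through its enol, and the catalyst should reduce the (3R)-ketone in the matched Felkin-type sense to the (3R,4R)-alcohol 7, which sets lactone C4 (the future C3'). The acid then lactonises through the 4-methoxybenzylic cation under thermodynamic control, so that lactone C5 (the future C2') ends trans to the aryl group on C4 whatever the carbinol configuration was; any cis-lactone formed equilibrates in the same way.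

Step 4
Reactants: 8 (4R,5S)-4-(3,5-dimethoxyphenyl)-5-(4-methoxyphenyl)oxolan-2-one
Product: 9 tert-butyl{[(2S,3R)-3-(3,5-dimethoxyphenyl)-2-(4-methoxyphenyl)-2,3-dihydrofuran-5-yl]oxy}dimethylsilane
Conditions: LiN(i-Pr)2, THF, −78 °C; t-BuMe2SiCl, DMPU, −78 °C to rt; pentane, filtration, no aqueous work-up; used crude
Reagents that add atoms: tert-butyldimethylsilyl chloride, CC(C)(C)[Si](C)(C)Cl
Why: O-silylation of a lactone lithium enolate gives the ketene silyl acetal; deprotonation occurs only at the carbon next to the carbonyl group, so both stereocentres are untouched.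

Step 5
Reactants: 10 4-methoxy-6-methyl-2H-pyran-2-one
Product: 11 4-methoxy-2-oxo-2H-pyran-6-carbaldehyde
Conditions: SeO2, 1,4-dioxane, 160 °C (sealed tube)
Reagents that add atoms: selenium dioxide, O=[Se]=O
Why: Riley oxidation of the vinylogously activated C6 methyl group; it is the only allylic C–H position of the pyrone.

Step 6
Reactants: 11 4-methoxy-2-oxo-2H-pyran-6-carbaldehyde
Product: 12 6-(hydroxymethyl)-4-methoxy-2H-pyran-2-one
Conditions: NaBH4, MeOH, 0 °C
Reagents that add atoms: none
Why: Chemoselective borohydride reduction of the aldehyde; the vinylogous carbonate of the pyrone is far less electrophilic at this temperature.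

Step 7
Reactants: 12 6-(hydroxymethyl)-4-methoxy-2H-pyran-2-one
Product: 13 6-{[(tert-butyldimethylsilyl)oxy]methyl}-4-methoxy-2H-pyran-2-one
Conditions: t-BuMe2SiCl, imidazole, DMF, rt
Reagents that add atoms: tert-butyldimethylsilyl chloride, CC(C)(C)[Si](C)(C)Cl
Why: Standard silylation of a primary alcohol; the silyl ether keeps the C6 substituent non-conjugating and inert to the ketene acetal.

Step 8
Reactants: 13 6-{[(tert-butyldimethylsilyl)oxy]methyl}-4-methoxy-2H-pyran-2-one
Product: 14 3-bromo-6-{[(tert-butyldimethylsilyl)oxy]methyl}-4-methoxy-2H-pyran-2-one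
Conditions: N-bromosuccinimide, MeCN, rt, dark
Reagents that add atoms: N-bromosuccinimide, O=C1CCC(=O)N1Br
Why: Electrophilic bromination of a 4-alkoxy-2-pyrone goes to C3, the enol-ether β-carbon activated by the 4-methoxy group; the bromine serves as a removable activator for the next step.

Step 9
Reactants: 9 tert-butyl{[(2S,3R)-3-(3,5-dimethoxyphenyl)-2-(4-methoxyphenyl)-2,3-dihydrofuran-5-yl]oxy}dimethylsilane; 14 3-bromo-6-{[(tert-butyldimethylsilyl)oxy]methyl}-4-methoxy-2H-pyran-2-one
Product: 17 (2S,3S)-7-bromo-4-{[(tert-butyldimethylsilyl)oxy]methyl}-3-(3,5-dimethoxyphenyl)-6-methoxy-2-(4-methoxyphenyl)-2,3-dihydro-1-benzofuran, via bridged lactone adduct 15 (not isolated), via cyclohexadiene ketal 16 (not isolated)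
Conditions: 9 (1.5 equiv), toluene, 110 °C (sealed tube)
Reagents that add atoms: none
Why: Proposed new method: the nucleophilic β-carbon of ketene silyl acetal 9 (future C3a') should attack C6 of bromopyrone 14, the terminus of its vinylogous lactone and the position that electron-rich alkenes attack in 3-bromo-2-pyrones, and the silyloxy-oxocarbenium carbon (future C7a') then closes onto the bromine-bearing C3 of the resulting dienolate, a stepwise or strongly asynchronous inverse-demand [4+2] addition that gives bridged lactone 15. The closest known reactions are the Diels–Alder reactions of 3-bromo- and 3,5-dibromo-2-pyrones with vinyl ethers and silyl enol ethers and of coumalates with ketene acetals, which give alkoxyarenes after loss of CO2 and alcohol; a 4-alkoxy-6-alkyl-2-pyrone has not been joined to a lactone-derived acetal in this way, and the bromine on C3 is there to lower the pyrone LUMO enough to offset the 4-methoxy donor. Ring C is closed by this intermolecular [4+2] annulation (in the stepwise limit the second bond forms by a 6-(enolexo)-exo-trig attack), 15 loses CO2 by retro-[4+2] to cyclohexadiene 16, and 16 aromatises by 1,2-elimination of t-BuMe2SiOH across C3a'–C7a'. No stereocentre is created in the product, because the four sp3 centres formed on the way all become aromatic carbons, and C2' and C3' lie on the saturated side of the dihydrofuran and are carried over unchanged. The step needs regioselectivity, which the polarity match (acetal β-carbon to C6, acetal carbon to C3) secures and the non-conjugating 6-alkyl group and the 3-bromine reinforce. It also needs aromatisation by loss of silanol and not of the ring oxygen, which is favoured because the silanolate is the better leaving group and the ring oxygen the better donor, and because ring opening would be reversible whereas loss of silanol is not.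

Step 10
Reactants: 17 (2S,3S)-7-bromo-4-{[(tert-butyldimethylsilyl)oxy]methyl}-3-(3,5-dimethoxyphenyl)-6-methoxy-2-(4-methoxyphenyl)-2,3-dihydro-1-benzofuran
Product: 18 (2S,3S)-4-{[(tert-butyldimethylsilyl)oxy]methyl}-3-(3,5-dimethoxyphenyl)-6-methoxy-2-(4-methoxyphenyl)-2,3-dihydro-1-benzofuran
Conditions: H2 (1 atm), Pd/C, Et3N, EtOAc, rt
Reagents that add atoms: none
Why: Catalytic hydrodehalogenation of an aryl bromide; the amine takes up HBr and slows hydrogenolysis of the benzylic C2–O bond and of the benzylic silyl ether.

Step 11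
Reactants: 18 (2S,3S)-4-{[(tert-butyldimethylsilyl)oxy]methyl}-3-(3,5-dimethoxyphenyl)-6-methoxy-2-(4-methoxyphenyl)-2,3-dihydro-1-benzofuran
Product: 19 [(2S,3S)-3-(3,5-dimethoxyphenyl)-6-methoxy-2-(4-methoxyphenyl)-2,3-dihydro-1-benzofuran-4-yl]methanol
Conditions: Bu4NF, THF, 0 °C to rt
Reagents that add atoms: none
Why: Fluoride cleavage of a primary silyl ether; nothing else in the molecule responds to fluoride.

Step 12
Reactants: 19 [(2S,3S)-3-(3,5-dimethoxyphenyl)-6-methoxy-2-(4-methoxyphenyl)-2,3-dihydro-1-benzofuran-4-yl]methanol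
Product: 20 (2S,3S)-3-(3,5-dimethoxyphenyl)-6-methoxy-2-(4-methoxyphenyl)-2,3-dihydro-1-benzofuran-4-carbaldehyde
Conditions: MnO2, CH2Cl2, rt
Reagents that add atoms: none
Why: Selective oxidation of a benzylic alcohol to the aldehyde without over-oxidation; the benzylic ether C–H bonds are not attacked under these conditions.

Step 13
Reactants: 20 (2S,3S)-3-(3,5-dimethoxyphenyl)-6-methoxy-2-(4-methoxyphenyl)-2,3-dihydro-1-benzofuran-4-carbaldehyde; 21 4-bromo-2-iodophenol
Product: 23 4-bromo-2-{[(2S,3S)-3-(3,5-dimethoxyphenyl)-6-methoxy-2-(4-methoxyphenyl)-2,3-dihydro-1-benzofuran-4-yl](hydroxy)methyl}phenol (both carbinol epimers), via aryl dimagnesium reagent 22 (not isolated)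
Conditions: 21 (2.5 equiv), MeMgCl, LiCl, THF, −20 °C; i-PrMgCl, −20 to 0 °C; then 20, −20 °C to rt; aq. NH4Cl
Reagents that add atoms: none
Why: Deprotonation of the phenol followed by iodine–magnesium exchange gives an ortho-magnesiated phenoxide that leaves the aryl bromide intact and adds to the aldehyde (Grignard addition). The new carbinol centre is uncontrolled and is erased in step 16.

Step 14
Reactants: 23 4-bromo-2-{[(2S,3S)-3-(3,5-dimethoxyphenyl)-6-methoxy-2-(4-methoxyphenyl)-2,3-dihydro-1-benzofuran-4-yl](hydroxy)methyl}phenol (both carbinol epimers)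
Product: 24 4-bromo-2-{[(2S,3S)-3-(3,5-dimethoxyphenyl)-6-methoxy-2-(4-methoxyphenyl)-2,3-dihydro-1-benzofuran-4-yl](4-methylbenzenesulfonyl)methyl}phenol (both epimers at the sulfone carbon)
Conditions: 4-MeC6H4SO2Na, HCO2H, THF/H2O, rt
Reagents that add atoms: sodium 4-methylbenzenesulfinate, Cc1ccc(S(=O)[O-])cc1.[Na+]
Why: Acid-mediated substitution of an ortho-hydroxybenzhydrol by sulfinate through the ortho-quinone methide or its cation gives the bench-stable quinone methide precursor; formic acid is too weak to open the ring C benzylic ether.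

Step 15
Reactants: 25 (1R,4R,5R)-4,7,7-trimethyl-6-thiabicyclo[3.2.1]octane (isothiocineole); 26 4-methoxybenzyl bromide
Product: 27 (1R,4R,5R)-6-(4-methoxybenzyl)-4,7,7-trimethyl-6-thiabicyclo[3.2.1]octan-6-ium trifluoromethanesulfonate
Conditions: LiOTf, CH2Cl2/H2O, rt
Reagents that add atoms: lithium trifluoromethanesulfonate, [Li+].[O-]S(=O)(=O)C(F)(F)F
Why: S-alkylation of the bicyclic sulfide on its open face, with exchange to a non-nucleophilic counter-ion so that the labile 4-methoxybenzyl sulfonium salt does not revert.

Step 16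
Reactants: 24 4-bromo-2-{[(2S,3S)-3-(3,5-dimethoxyphenyl)-6-methoxy-2-(4-methoxyphenyl)-2,3-dihydro-1-benzofuran-4-yl](4-methylbenzenesulfonyl)methyl}phenol (both epimers at the sulfone carbon); 27 (1R,4R,5R)-6-(4-methoxybenzyl)-4,7,7-trimethyl-6-thiabicyclo[3.2.1]octan-6-ium trifluoromethanesulfonate
Product: 30 (2S,3S)-5-bromo-3-[(2S,3S)-3-(3,5-dimethoxyphenyl)-6-methoxy-2-(4-methoxyphenyl)-2,3-dihydro-1-benzofuran-4-yl]-2-(4-methoxyphenyl)-2,3-dihydro-1-benzofuran, via ortho-quinone methide 28 (not isolated), via sulfonium ylide 29 (not isolated)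
Conditions: Cs2CO3, CH2Cl2, 0 °C to rt
Reagents that add atoms: none
Why: Sulfur-ylide [4+1] annulation: base eliminates sulfinate to quinone methide 28 and deprotonates 27 to ylide 29, the ylide adds to the exocyclic carbon, and the phenoxide displaces the sulfide by 5-exo-tet SN2. C2 is set by the face of the ylide that the chiral sulfide leaves open (with inversion in the ring closure), and C3 follows as trans through the anti-betaine.

Step 17
Reactants: 30 (2S,3S)-5-bromo-3-[(2S,3S)-3-(3,5-dimethoxyphenyl)-6-methoxy-2-(4-methoxyphenyl)-2,3-dihydro-1-benzofuran-4-yl]-2-(4-methoxyphenyl)-2,3-dihydro-1-benzofuran; 31 1-ethenyl-3,5-dimethoxybenzene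
Product: 32 (2S,3S)-3-(3,5-dimethoxyphenyl)-4-{(2S,3S)-5-[(E)-2-(3,5-dimethoxyphenyl)ethenyl]-2-(4-methoxyphenyl)-2,3-dihydro-1-benzofuran-3-yl}-6-methoxy-2-(4-methoxyphenyl)-2,3-dihydro-1-benzofuran
Conditions: Pd(OAc)2 (5 mol%), P(o-tol)3, Et3N, DMF, 110 °C
Reagents that add atoms: none
Why: Mizoroki–Heck coupling of an aryl bromide with a styrene; syn insertion and syn β-hydride elimination give the E-stilbene, and no stereocentre lies near the reacting carbon.

Step 18
Reactants: 32 (2S,3S)-3-(3,5-dimethoxyphenyl)-4-{(2S,3S)-5-[(E)-2-(3,5-dimethoxyphenyl)ethenyl]-2-(4-methoxyphenyl)-2,3-dihydro-1-benzofuran-3-yl}-6-methoxy-2-(4-methoxyphenyl)-2,3-dihydro-1-benzofuran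
Product: 33 trans-diptoindonesin B
Conditions: BBr3 (excess), CH2Cl2, −78 to 0 °C; then MeOH, H2O
Reagents that add atoms: none
Why: Lewis-acid cleavage of aryl methyl ethers, the usual last step for methylated resveratrol oligomers. Should the benzylic C2–O1 or C2'–O1' bond ionise reversibly, re-closure restores the thermodynamically preferred trans arrangement, which is the one required.

## Compound list

1 | 3,5-dimethoxyphenylacetic acid | COc1cc(CC(=O)O)cc(OC)c1 | starting material
2 | anisole | COc1ccccc1 | starting material
3 | 3,5-dimethoxyphenylacetyl chloride | COc1cc(CC(=O)Cl)cc(OC)c1 | intermediate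
4 | 2-(3,5-dimethoxyphenyl)-1-(4-methoxyphenyl)ethan-1-one | COc1ccc(C(=O)Cc2cc(OC)cc(OC)c2)cc1 | intermediate
5 | ethyl bromoacetate | CCOC(=O)CBr | starting material
6 | ethyl 3-(3,5-dimethoxyphenyl)-4-(4-methoxyphenyl)-4-oxobutanoate (racemic) | CCOC(=O)CC(c1cc(OC)cc(OC)c1)C(=O)c1ccc(OC)cc1 | intermediate
7 | ethyl (3R,4R)-3-(3,5-dimethoxyphenyl)-4-hydroxy-4-(4-methoxyphenyl)butanoate (syn hydroxy ester) | CCOC(=O)C[C@H](c1cc(OC)cc(OC)c1)[C@@H](O)c1ccc(OC)cc1 | intermediate
8 | (4R,5S)-4-(3,5-dimethoxyphenyl)-5-(4-methoxyphenyl)oxolan-2-one (trans-lactone) | O=C1C[C@H](c2cc(OC)cc(OC)c2)[C@@H](c2ccc(OC)cc2)O1 | intermediate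
9 | tert-butyl{[(2S,3R)-3-(3,5-dimethoxyphenyl)-2-(4-methoxyphenyl)-2,3-dihydrofuran-5-yl]oxy}dimethylsilane (ketene silyl acetal of 8) | COc1ccc([C@H]2OC(O[Si](C)(C)C(C)(C)C)=C[C@@H]2c2cc(OC)cc(OC)c2)cc1 | intermediate
10 | 4-methoxy-6-methyl-2H-pyran-2-one | COC1=CC(=O)OC(C)=C1 | starting material
11 | 4-methoxy-2-oxo-2H-pyran-6-carbaldehyde | COC1=CC(=O)OC(C=O)=C1 | intermediate
12 | 6-(hydroxymethyl)-4-methoxy-2H-pyran-2-one | COC1=CC(=O)OC(CO)=C1 | intermediate
13 | 6-{[(tert-butyldimethylsilyl)oxy]methyl}-4-methoxy-2H-pyran-2-one | COC1=CC(=O)OC(CO[Si](C)(C)C(C)(C)C)=C1 | intermediate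
14 | 3-bromo-6-{[(tert-butyldimethylsilyl)oxy]methyl}-4-methoxy-2H-pyran-2-one | COC1=C(Br)C(=O)OC(CO[Si](C)(C)C(C)(C)C)=C1 | intermediate
15 | bridged lactone adduct: 2-oxabicyclo[2.2.2]oct-5-en-3-one with Br on the bridgehead next to the carbonyl, CH2OSiMe2t-Bu on the other bridgehead and OMe on the alkene, fused through its two saturated carbons to the tetrahydrofuran ring of 9 (acetal carbon bearing OSiMe2t-Bu bonded to the Br bridgehead; C2' and C3' as in 9; four new centres undefined) | COC1=CC2(CO[Si](C)(C)C(C)(C)C)OC(=O)C1(Br)C1(O[Si](C)(C)C(C)(C)C)O[C@H](c3ccc(OC)cc3)[C@@H](c3cc(OC)cc(OC)c3)C12 | intermediate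
16 | cyclohexadiene ketal: 7-bromo-7a-[(tert-butyldimethylsilyl)oxy]-4-{[(tert-butyldimethylsilyl)oxy]methyl}-3-(3,5-dimethoxyphenyl)-6-methoxy-2-(4-methoxyphenyl)-2,3,3a,7a-tetrahydro-1-benzofuran (C2 and C3 as in 17; C3a and C7a undefined) | COC1=C(Br)C2(O[Si](C)(C)C(C)(C)C)O[C@H](c3ccc(OC)cc3)[C@@H](c3cc(OC)cc(OC)c3)C2C(CO[Si](C)(C)C(C)(C)C)=C1 | intermediate
17 | (2S,3S)-7-bromo-4-{[(tert-butyldimethylsilyl)oxy]methyl}-3-(3,5-dimethoxyphenyl)-6-methoxy-2-(4-methoxyphenyl)-2,3-dihydro-1-benzofuran | CC(C)(C)[Si](C)(C)OCc1cc(OC)c(Br)c2c1[C@H](c1cc(OC)cc(OC)c1)[C@@H](c1ccc(OC)cc1)O2 | intermediate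
18 | (2S,3S)-4-{[(tert-butyldimethylsilyl)oxy]methyl}-3-(3,5-dimethoxyphenyl)-6-methoxy-2-(4-methoxyphenyl)-2,3-dihydro-1-benzofuran | CC(C)(C)[Si](C)(C)OCc1cc(OC)cc2c1[C@H](c1cc(OC)cc(OC)c1)[C@@H](c1ccc(OC)cc1)O2 | intermediate
19 | [(2S,3S)-3-(3,5-dimethoxyphenyl)-6-methoxy-2-(4-methoxyphenyl)-2,3-dihydro-1-benzofuran-4-yl]methanol | OCc1cc(OC)cc2c1[C@H](c1cc(OC)cc(OC)c1)[C@@H](c1ccc(OC)cc1)O2 | intermediate
20 | (2S,3S)-3-(3,5-dimethoxyphenyl)-6-methoxy-2-(4-methoxyphenyl)-2,3-dihydro-1-benzofuran-4-carbaldehyde | O=Cc1cc(OC)cc2c1[C@H](c1cc(OC)cc(OC)c1)[C@@H](c1ccc(OC)cc1)O2 | intermediate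
21 | 4-bromo-2-iodophenol | Oc1ccc(Br)cc1I | starting material
22 | chloromagnesium 4-bromo-2-(chloromagnesio)phenoxide (aryl dimagnesium reagent) | Cl[Mg]Oc1ccc(Br)cc1[Mg]Cl | intermediate
23 | 4-bromo-2-{[(2S,3S)-3-(3,5-dimethoxyphenyl)-6-methoxy-2-(4-methoxyphenyl)-2,3-dihydro-1-benzofuran-4-yl](hydroxy)methyl}phenol (both carbinol epimers) | Oc1ccc(Br)cc1C(O)c1cc(OC)cc2c1[C@H](c1cc(OC)cc(OC)c1)[C@@H](c1ccc(OC)cc1)O2 | intermediate
24 | 4-bromo-2-{[(2S,3S)-3-(3,5-dimethoxyphenyl)-6-methoxy-2-(4-methoxyphenyl)-2,3-dihydro-1-benzofuran-4-yl](4-methylbenzenesulfonyl)methyl}phenol (both epimers at the sulfone carbon) | Cc1ccc(S(=O)(=O)C(c2cc(Br)ccc2O)c2cc(OC)cc3c2[C@H](c2cc(OC)cc(OC)c2)[C@@H](c2ccc(OC)cc2)O3)cc1 | intermediate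
25 | (1R,4R,5R)-4,7,7-trimethyl-6-thiabicyclo[3.2.1]octane (isothiocineole; commercial, or one step from (R)-limonene and sulfur) | C[C@@H]1CC[C@@H]2C[C@H]1SC2(C)C | starting material
26 | 4-methoxybenzyl bromide | COc1ccc(CBr)cc1 | starting material
27 | (1R,4R,5R)-6-(4-methoxybenzyl)-4,7,7-trimethyl-6-thiabicyclo[3.2.1]octan-6-ium trifluoromethanesulfonate (configuration at sulfur as formed, not assigned) | C[C@@H]1CC[C@@H]2C[C@H]1[S+](Cc1ccc(OC)cc1)C2(C)C.[O-]S(=O)(=O)C(F)(F)F | intermediate
28 | 4-bromo-6-{[(2S,3S)-3-(3,5-dimethoxyphenyl)-6-methoxy-2-(4-methoxyphenyl)-2,3-dihydro-1-benzofuran-4-yl]methylidene}cyclohexa-2,4-dien-1-one (ortho-quinone methide, alkene geometry not defined) | O=C1C=CC(Br)=CC1=Cc1cc(OC)cc2c1[C@H](c1cc(OC)cc(OC)c1)[C@@H](c1ccc(OC)cc1)O2 | intermediate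
29 | 4-methoxybenzylide of sulfonium salt 27 (sulfonium ylide) | C[C@@H]1CC[C@@H]2C[C@H]1[S+]([CH-]c1ccc(OC)cc1)C2(C)C | intermediate
30 | (2S,3S)-5-bromo-3-[(2S,3S)-3-(3,5-dimethoxyphenyl)-6-methoxy-2-(4-methoxyphenyl)-2,3-dihydro-1-benzofuran-4-yl]-2-(4-methoxyphenyl)-2,3-dihydro-1-benzofuran | COc1ccc([C@H]2Oc3ccc(Br)cc3[C@@H]2c2cc(OC)cc3c2[C@H](c2cc(OC)cc(OC)c2)[C@@H](c2ccc(OC)cc2)O3)cc1 | intermediate
31 | 1-ethenyl-3,5-dimethoxybenzene (3,5-dimethoxystyrene) | C=Cc1cc(OC)cc(OC)c1 | starting material
32 | hepta-O-methyl trans-diptoindonesin B: (2S,3S)-3-(3,5-dimethoxyphenyl)-4-{(2S,3S)-5-[(E)-2-(3,5-dimethoxyphenyl)ethenyl]-2-(4-methoxyphenyl)-2,3-dihydro-1-benzofuran-3-yl}-6-methoxy-2-(4-methoxyphenyl)-2,3-dihydro-1-benzofuran | COc1ccc([C@H]2Oc3ccc(/C=C/c4cc(OC)cc(OC)c4)cc3[C@@H]2c2cc(OC)cc3c2[C@H](c2cc(OC)cc(OC)c2)[C@@H](c2ccc(OC)cc2)O3)cc1 | intermediate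
33 | trans-diptoindonesin B: 5-[(E)-2-{(2S,3S)-3-[(2S,3S)-3-(3,5-dihydroxyphenyl)-6-hydroxy-2-(4-hydroxyphenyl)-2,3-dihydro-1-benzofuran-4-yl]-2-(4-hydroxyphenyl)-2,3-dihydro-1-benzofuran-5-yl}ethenyl]benzene-1,3-diol | Oc1ccc([C@H]2Oc3ccc(/C=C/c4cc(O)cc(O)c4)cc3[C@@H]2c2cc(O)cc3c2[C@H](c2cc(O)cc(O)c2)[C@@H](c2ccc(O)cc2)O3)cc1 | target

## Step count and risks

Total: 18 steps. Longest linear sequence: 13 steps (steps 1–4, 9–14 and 16–18; the pyrone branch through steps 5–8 is equally long).

**Step 9 (key step).** The donor-substituted pyrone may simply be too unreactive, so that the ketene acetal is lost by desilylation or silyl migration before it adds. The acetal may add at C4 with displacement of methoxide. The intermediate may aromatise by expelling the ring oxygen instead of the silanol. The fallback uses known chemistry and builds ring C by the ylide annulation that the route uses for ring A. It sets out from sulfonium salt 27 and commercial 1-bromo-3,5-dimethoxybenzene and comes back to the route at aldehyde 20. Vilsmeier–Haack formylation gives 2-bromo-4,6-dimethoxybenzaldehyde F1. BCl3 removes the methyl group ortho to the aldehyde through chelation and gives 2-bromo-6-hydroxy-4-methoxybenzaldehyde F2. Excess 3,5-dimethoxyphenylmagnesium bromide gives 3-bromo-2-[(3,5-dimethoxyphenyl)(hydroxy)methyl]-5-methoxyphenol F3. Sodium 4-methylbenzenesulfinate in formic acid gives 3-bromo-2-[(3,5-dimethoxyphenyl)(4-methylbenzenesulfonyl)methyl]-5-methoxyphenol F4. Cs2CO3 and 27 give (2S,3S)-4-bromo-3-(3,5-dimethoxyphenyl)-6-methoxy-2-(4-methoxyphenyl)-2,3-dihydro-1-benzofuran F5. Bromine–lithium exchange with n-BuLi and a DMF quench then give 20.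

**Step 3.** Racemisation of the α-aryl ketone may be slower than its reduction, which would leave a plain kinetic resolution. The matched pairing may be less pronounced than assumed. During the ionising lactonisation, loss of a proton from the cation to a stilbene would erode the configuration at lactone C4. The fallback is a classical resolution that sets out from keto ester 6 and returns at lactone 8. NaBH4 reduction and acid treatment give racemic trans-4-(3,5-dimethoxyphenyl)-5-(4-methoxyphenyl)oxolan-2-one F6. Aminolysis with (S)-1-phenylethylamine gives (3R,4S)-3-(3,5-dimethoxyphenyl)-4-hydroxy-4-(4-methoxyphenyl)-N-[(1S)-1-phenylethyl]butanamide F7 and its (3S,4R) diastereomer F8, which are separated by crystallisation or chromatography. Acid-mediated relactonisation of F7 releases the amine and gives 8.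

**Step 16.** The chiral ylide may discriminate poorly between the faces of a hindered quinone methide that already carries the ring C stereocentres (a mismatched pairing). The 4-methoxybenzyl sulfonium salt of the bulky sulfide may dealkylate. The quinone methide may oligomerise before it is trapped. The fallback sets out from sulfone 24 and returns at bromide 30. The robust achiral salt 1-(4-methoxybenzyl)thiolan-1-ium bromide F9, made from tetrahydrothiophene and 26, is used with Cs2CO3. The annulation remains trans-selective and gives 30 together with its (2R,3R) ring A diastereomer F10. The two are separable by chromatography because the ring C stereocentres make them diastereomers.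

**Step 18.** BBr3 may ionise the benzylic C2–O1 and C2'–O1' bonds and lead to ring-opened or rearranged material. The electron-rich stilbene may add HBr or undergo cationic oligomerisation. The fallback moves the demethylation in front of the coupling; it sets out from bromide 30 and ends at target 33. BBr3 on 30 gives the pentaphenol (2S,3S)-5-bromo-3-[(2S,3S)-3-(3,5-dihydroxyphenyl)-6-hydroxy-2-(4-hydroxyphenyl)-2,3-dihydro-1-benzofuran-4-yl]-2-(4-hydroxyphenyl)-2,3-dihydro-1-benzofuran F11, with no alkene present. Mizoroki–Heck coupling of F11 with 3,5-diacetoxystyrene gives the di-O-acetate of the target on the styryl ring F12. K2CO3 in methanol then removes the acetates to give 33.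

## Further compounds

F1 | step 9 | 2-bromo-4,6-dimethoxybenzaldehyde | COc1cc(OC)c(C=O)c(Br)c1
F2 | step 9 | 2-bromo-6-hydroxy-4-methoxybenzaldehyde | COc1cc(O)c(C=O)c(Br)c1
F3 | step 9 | 3-bromo-2-[(3,5-dimethoxyphenyl)(hydroxy)methyl]-5-methoxyphenol (racemic) | COc1cc(O)c(C(O)c2cc(OC)cc(OC)c2)c(Br)c1
F4 | step 9 | 3-bromo-2-[(3,5-dimethoxyphenyl)(4-methylbenzenesulfonyl)methyl]-5-methoxyphenol (racemic) | COc1cc(O)c(C(c2cc(OC)cc(OC)c2)S(=O)(=O)c2ccc(C)cc2)c(Br)c1
F5 | step 9 | (2S,3S)-4-bromo-3-(3,5-dimethoxyphenyl)-6-methoxy-2-(4-methoxyphenyl)-2,3-dihydro-1-benzofuran | Brc1cc(OC)cc2c1[C@H](c1cc(OC)cc(OC)c1)[C@@H](c1ccc(OC)cc1)O2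
F6 | step 3 | racemic trans-4-(3,5-dimethoxyphenyl)-5-(4-methoxyphenyl)oxolan-2-one | O=C1C[C@H](c2cc(OC)cc(OC)c2)[C@@H](c2ccc(OC)cc2)O1.O=C1C[C@@H](c2cc(OC)cc(OC)c2)[C@H](c2ccc(OC)cc2)O1
F7 | step 3 | (3R,4S)-3-(3,5-dimethoxyphenyl)-4-hydroxy-4-(4-methoxyphenyl)-N-[(1S)-1-phenylethyl]butanamide | C[C@H](NC(=O)C[C@H](c1cc(OC)cc(OC)c1)[C@H](O)c1ccc(OC)cc1)c1ccccc1
F8 | step 3 | (3S,4R)-3-(3,5-dimethoxyphenyl)-4-hydroxy-4-(4-methoxyphenyl)-N-[(1S)-1-phenylethyl]butanamide | C[C@H](NC(=O)C[C@@H](c1cc(OC)cc(OC)c1)[C@@H](O)c1ccc(OC)cc1)c1ccccc1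
F9 | step 16 | 1-(4-methoxybenzyl)thiolan-1-ium bromide | COc1ccc(C[S+]2CCCC2)cc1.[Br-]
F10 | step 16 | (2R,3R)-5-bromo-3-[(2S,3S)-3-(3,5-dimethoxyphenyl)-6-methoxy-2-(4-methoxyphenyl)-2,3-dihydro-1-benzofuran-4-yl]-2-(4-methoxyphenyl)-2,3-dihydro-1-benzofuran | COc1ccc([C@@H]2Oc3ccc(Br)cc3[C@H]2c2cc(OC)cc3c2[C@H](c2cc(OC)cc(OC)c2)[C@@H](c2ccc(OC)cc2)O3)cc1
F11 | step 18 | (2S,3S)-5-bromo-3-[(2S,3S)-3-(3,5-dihydroxyphenyl)-6-hydroxy-2-(4-hydroxyphenyl)-2,3-dihydro-1-benzofuran-4-yl]-2-(4-hydroxyphenyl)-2,3-dihydro-1-benzofuran | Oc1ccc([C@H]2Oc3ccc(Br)cc3[C@@H]2c2cc(O)cc3c2[C@H](c2cc(O)cc(O)c2)[C@@H](c2ccc(O)cc2)O3)cc1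
F12 | step 18 | trans-diptoindonesin B di-O-acetate on the styryl ring | Oc1ccc([C@H]2Oc3ccc(/C=C/c4cc(OC(C)=O)cc(OC(C)=O)c4)cc3[C@@H]2c2cc(O)cc3c2[C@H](c2cc(O)cc(O)c2)[C@@H](c2ccc(O)cc2)O3)cc1
A1 | alternative 1 | 4-bromo-2-[{2-[(3,5-dimethoxyphenyl)(4-methylbenzenesulfonyl)methyl]-3-hydroxy-5-methoxyphenyl}(4-methylbenzenesulfonyl)methyl]phenol | Cc1ccc(S(=O)(=O)C(c2cc(Br)ccc2O)c2cc(OC)cc(O)c2C(c2cc(OC)cc(OC)c2)S(=O)(=O)c2ccc(C)cc2)cc1
A2 | alternative 1 | penta-O-methyl 5-bromo core with both trans dihydrofurans (identical with 30) | COc1ccc([C@H]2Oc3ccc(Br)cc3[C@@H]2c2cc(OC)cc3c2[C@H](c2cc(OC)cc(OC)c2)[C@@H](c2ccc(OC)cc2)O3)cc1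
A3 | alternative 2 | 5-bromo-3-(3,5-dimethoxybenzoyl)-1-benzofuran-2(3H)-one | O=C1Oc2ccc(Br)cc2C1C(=O)c1cc(OC)cc(OC)c1
A4 | alternative 2 | 3,5-dimethoxy-2-(trimethylsilyl)phenyl trifluoromethanesulfonate | COc1cc(OC)c([Si](C)(C)C)c(OS(=O)(=O)C(F)(F)F)c1
A5 | alternative 2 | 5-bromo-3-[2-(3,5-dimethoxybenzoyl)-3,5-dimethoxyphenyl]-1-benzofuran-2(3H)-one (C3 racemic) | O=C1Oc2ccc(Br)cc2C1c1cc(OC)cc(OC)c1C(=O)c1cc(OC)cc(OC)c1
A6 | alternative 3 | 2-[(E)-2-{(2S,3S)-3-(3,5-dimethoxyphenyl)-6-methoxy-2-(4-methoxyphenyl)-2,3-dihydro-1-benzofuran-4-yl}ethenyl]-4,4,5,5-tetramethyl-1,3,2-dioxaborolane | CC1(C)OB(/C=C/c2cc(OC)cc3c2[C@H](c2cc(OC)cc(OC)c2)[C@@H](c2ccc(OC)cc2)O3)OC1(C)C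
A7 | alternative 3 | methyl 4-fluoro-3-{[(trifluoromethyl)sulfonyl]oxy}benzoate | COC(=O)c1ccc(F)c(OS(=O)(=O)C(F)(F)F)c1
A8 | alternative 3 | 4-methoxyphenyllithium | [Li]c1ccc(OC)cc1
A9 | alternative 3 | secondary pinacol boronic ester with boron on C2 and the ring A aryl (2-fluoro-5-methoxycarbonylphenyl) on C3 | COc1ccc([C@@H](B2OC(C)(C)C(C)(C)O2)[C@H](c2cc(C(=O)OC)ccc2F)c2cc(OC)cc3c2[C@H](c2cc(OC)cc(OC)c2)[C@@H](c2ccc(OC)cc2)O3)cc1
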